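**Retrosynthetic overview**
1. The route rests on the 1,3-diol C9(OH)–C8H–C7H(OH), with ring B (at its C5, ortho to the phenol oxygen) on C8 and guaiacyl ring C on C7. This unit is read as the adduct of formaldehyde to an E-stilbene C8=C7.
2. The 7R,8R diol comes from a trans-4,5-diaryl-1,3-dioxane, made from the stilbene and two CH2O by an asymmetric acid-catalysed Prins reaction on the finished lactone skeleton (C8–C9 and C7–O formed, dioxane closed).
3. The stilbene comes from a Heck coupling of the ring B 5-iodo acetate with 4-benzyloxy-3-methoxystyrene; the iodide comes from ortho-iodination of the only free phenol of ring-A-O-benzyl matairesinol.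
4. That lactone comes from trans alkylation of an (R)-4-benzylbutyrolactone with the ring A benzyl bromide; its stereocentre comes from an Evans alkylation of a dihydroferulic acid imide.
5. Ring order: butyrolactone (step 5), then the 1,3-dioxane (step 13), which is opened again in step 14.

Key step: step 13

Assumption: the sense of induction of a confined acid on a stilbene cannot be derived from first principles; both antipodes of the catalyst are accessible from (R)- or (S)-BINOL, and the antipode that directs formaldehyde to the Re face of C8 is the one used in step 13.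

Ring B numbering used below: C1 bears the lactone CH2, C3 the OMe, C4 the oxygen, C5 the new side chain.

**Step 1**
Reactants: 1 3-(4-hydroxy-3-methoxyphenyl)propanoic acid (dihydroferulic acid)
Product: 3 3-[4-(tert-butyldimethylsilyloxy)-3-methoxyphenyl]propanoic acid, via bis-silylated acid 2 (not isolated)
Conditions: TBSCl (2.3 equiv), imidazole, DMF, rt; then AcOH/THF/H2O, rt
Reagents that add atoms: tert-butyldimethylsilyl chloride, CC(C)(C)[Si](C)(C)Cl
Why: Silyl ether formation on both acidic OH groups followed by selective hydrolysis of the far more labile silyl ester leaves only the aryl silyl ether.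

**Step 2**
Reactants: 3 3-[4-(tert-butyldimethylsilyloxy)-3-methoxyphenyl]propanoic acid; 4 (S)-4-benzyl-1,3-oxazolidin-2-one
Product: 6 (S)-4-benzyl-3-{3-[4-(tert-butyldimethylsilyloxy)-3-methoxyphenyl]propanoyl}-1,3-oxazolidin-2-one, via mixed pivalic anhydride 5 (not isolated)
Conditions: PivCl, Et3N, THF, −20 °C; then LiCl, 4, −20 °C → rt
Reagents that add atoms: none
Why: N-acylation of the Evans auxiliary through the mixed anhydride, whose hindered pivaloyl carbonyl is not attacked, so only the arylpropanoyl group is transferred.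

**Step 3**
Reactants: 6 the N-acyl oxazolidinone
Product: 8 tert-butyl (3R)-4-[(4S)-4-benzyl-2-oxo-1,3-oxazolidin-3-yl]-3-[4-(tert-butyldimethylsilyloxy)-3-methoxybenzyl]-4-oxobutanoate, via sodium enolate 7 (not isolated)
Conditions: NaN(SiMe3)2, THF, −78 °C; then BrCH2CO2tBu, −78 → −40 °C
Reagents that add atoms: tert-butyl bromoacetate, BrCC(=O)OC(C)(C)C
Why: Evans asymmetric alkylation, in which the chelated sodium (Z)-enolate is alkylated on the face opposite the benzyl group of the (S)-auxiliary, setting the future lactone C4 as R.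

**Step 4**
Reactants: 8 the alkylated imide
Product: 9 tert-butyl (R)-4-hydroxy-3-[4-(tert-butyldimethylsilyloxy)-3-methoxybenzyl]butanoate
Conditions: LiBH4, MeOH (1 equiv), THF, 0 °C
Reagents that add atoms: none
Why: Reductive cleavage of the N-acyl oxazolidinone gives the primary alcohol and returns the auxiliary, while the tert-butyl ester and the aryl silyl ether are not reduced at 0 °C and the stereocentre is not epimerised.

**Step 5**
Reactants: 9 the hydroxy tert-butyl ester
Product: 10 (R)-4-[4-(tert-butyldimethylsilyloxy)-3-methoxybenzyl]dihydrofuran-2(3H)-one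
Conditions: TFA, CH2Cl2, 0 °C → rt
Reagents that add atoms: none
Why: Acid-mediated loss of the tert-butyl group and lactonisation of the γ-hydroxy acid (five-membered ring closure by acyl substitution), which the aryl silyl ether tolerates under anhydrous conditions.

**Step 6**
Reactants: 11 4-benzyloxy-3-methoxybenzyl alcohol
Product: 12 4-benzyloxy-3-methoxybenzyl bromide
Conditions: PBr3 (0.4 equiv), Et2O, 0 °C
Reagents that add atoms: phosphorus tribromide, BrP(Br)Br
Why: Standard conversion of a benzylic alcohol into the bromide by nucleophilic substitution of its phosphite ester.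

**Step 7**
Reactants: 10 the (R)-lactone; 12 4-benzyloxy-3-methoxybenzyl bromide
Product: 14 (3R,4R)-3-(4-benzyloxy-3-methoxybenzyl)-4-[4-(tert-butyldimethylsilyloxy)-3-methoxybenzyl]dihydrofuran-2(3H)-one, via lithium enolate 13 (not isolated)
Conditions: LiN(iPr)2, THF, −78 °C; then 12, −78 → −30 °C
Reagents that add atoms: none
Why: Alkylation of the lactone enolate by the benzylic bromide anti to the C4 benzyl group should give the trans-3,4-disubstituted lactone, setting C3 as R by substrate control (the trans isomer is also the thermodynamic one).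

**Step 8**
Reactants: 14 the silyl-protected trans lactone
Product: 15 (3R,4R)-3-(4-benzyloxy-3-methoxybenzyl)-4-(4-hydroxy-3-methoxybenzyl)dihydrofuran-2(3H)-one (ring A benzyl ether of matairesinol)
Conditions: Bu4NF, AcOH, THF, 0 °C
Reagents that add atoms: none
Why: Fluoride-mediated desilylation of the aryl silyl ether, with acetic acid buffering the phenoxide so that the lactone and its α-centre are left alone.

**Step 9**
Reactants: 15 ring A benzyl ether of matairesinol
Product: 16 (3R,4R)-3-(4-benzyloxy-3-methoxybenzyl)-4-(4-hydroxy-3-iodo-5-methoxybenzyl)dihydrofuran-2(3H)-one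
Conditions: I2, NaHCO3, THF/H2O, 0 °C → rt; Na2S2O3 work-up
Reagents that add atoms: iodine, II
Why: Electrophilic aromatic iodination through the phenoxide: only ring B has a free phenol, its para position and one ortho position are blocked, so iodine enters at C5, and the benzyl-protected ring A does not react with I2 under these weakly basic conditions.

**Step 10**
Reactants: 16 the iodophenol
Product: 17 (3R,4R)-4-(4-acetoxy-3-iodo-5-methoxybenzyl)-3-(4-benzyloxy-3-methoxybenzyl)dihydrofuran-2(3H)-one
Conditions: Ac2O, pyridine, DMAP (cat.), CH2Cl2, rt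
Reagents that add atoms: acetic anhydride, CC(=O)OC(C)=O
Why: DMAP-catalysed O-acetylation of the hindered phenol, which makes the ring B oxygen non-nucleophilic for the key step.

**Step 11**
Reactants: 18 2-methoxy-4-vinylphenol
Product: 19 1-benzyloxy-2-methoxy-4-vinylbenzene (4-benzyloxy-3-methoxystyrene)
Conditions: BnBr, K2CO3, DMF, rt
Reagents that add atoms: benzyl bromide, BrCc1ccccc1
Why: Williamson ether synthesis on the phenoxide, run with mild base at room temperature to avoid polymerisation of the styrene.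

**Step 12**
Reactants: 17 the ring B iodo acetate; 19 4-benzyloxy-3-methoxystyrene
Product: 20 (3R,4R)-4-{4-acetoxy-3-[(E)-2-(4-benzyloxy-3-methoxyphenyl)ethenyl]-5-methoxybenzyl}-3-(4-benzyloxy-3-methoxybenzyl)dihydrofuran-2(3H)-one
Conditions: Pd(OAc)2 (5 mol %), P(o-tol)3 (10 mol %), Et3N, DMF, 90 °C
Reagents that add atoms: none
Why: Mizoroki–Heck reaction, in which oxidative addition of the aryl iodide to zerovalent palladium, insertion of the styrene at its terminal carbon and syn β-hydride elimination give the E-stilbene, while the aryl acetate, the lactone and the benzyl ethers are stable to Et3N in dry DMF.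

**Step 13**
Reactants: 20 the E-stilbene; 21 paraformaldehyde (formaldehyde source)
Product: 22 (3R,4R)-4-{4-acetoxy-3-[(4R,5R)-4-(4-benzyloxy-3-methoxyphenyl)-1,3-dioxan-5-yl]-5-methoxybenzyl}-3-(4-benzyloxy-3-methoxybenzyl)dihydrofuran-2(3H)-one
Conditions: (CH2O)n (6 equiv CH2O), confined chiral imino-imidodiphosphate Brønsted acid (two 3,3'-diaryl-BINOL phosphorus units bridged by NH, one P=O and one P=N–SO2CF3; 10 mol %), CHCl3, 0 °C → rt
Reagents that add atoms: paraformaldehyde 21 as formaldehyde, C=O (two units)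
Why: Proposed new method: the chiral acid activates formaldehyde (or a short oligomer) and C8 of the stilbene attacks its carbon from the Re face, so that positive charge builds at C7, where the para-benzyloxy group of ring C stabilises it far better than the twisted ortho-acetoxy and the meta-methoxy group of ring B could stabilise charge at C8; this fixes the regiochemistry as C8–C9 and then C7–O. The hemiacetal oxygen of a second formaldehyde unit then captures C7 in a six-membered ring closure (stepwise cation capture or its concerted asynchronous equivalent) to give the 1,3-dioxane; the closest known reaction type is the confined-acid-catalysed asymmetric Prins reaction of terminal styrenes with paraformaldehyde to 4-aryl-1,3-dioxanes, and the classical Prins reaction of anethole-type β-substituted styrenes shows that 1,2-disubstituted aryl alkenes can take part. C8 is set by the catalyst pocket, which selects the alkene face; C7 follows from syn addition across the E alkene and, because the para-alkoxybenzylic C7–O bond can re-ionise under the acid, also from equilibration to the diequatorial trans isomer, so both paths lead to 4R,5R. The step needs chemoselectivity for the alkene over the electron-rich rings A and C and over the ring B oxygen, and the acetate secures the latter by making that oxygen non-nucleophilic, so closure to a dihydrobenzofuran cannot compete, and by lowering the electron density of ring B. The lactone stereocentres lie many bonds from the alkene, so catalyst control is expected to dominate, and the unwanted isomers are diastereomers that can be removed by chromatography.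

**Step 14**
Reactants: 22 the (4R,5R)-dioxane
Product: 24 (3R,4R)-4-{4-acetoxy-3-[(1R,2R)-1-(4-benzyloxy-3-methoxyphenyl)-1,3-dihydroxypropan-2-yl]-5-methoxybenzyl}-3-(4-benzyloxy-3-methoxybenzyl)dihydrofuran-2(3H)-one, via bipyridinium ether 23 (not isolated)
Conditions: TMSOTf, 2,2'-bipyridyl, CH2Cl2, 0 °C → rt; then H2O, rt
Reagents that add atoms: none
Why: Silyl triflate/bipyridyl cleavage of a methylene acetal, in which bipyridyl attacks the unhindered O–CH2–O carbon of the silylated acetal and water hydrolyses the resulting pyridinium ether; because this is steered by access to the methylene carbon and not by cation stability, the para-benzyloxybenzylic C7–O bond should not ionise and C7 and C8 are retained, whereas protic transacetalisation would risk scrambling C7.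

**Step 15**
Reactants: 24 the diol acetate
Product: 25 (3R,4R)-3-(4-benzyloxy-3-methoxybenzyl)-4-{3-[(1R,2R)-1-(4-benzyloxy-3-methoxyphenyl)-1,3-dihydroxypropan-2-yl]-4-hydroxy-5-methoxybenzyl}dihydrofuran-2(3H)-one
Conditions: K2CO3 (0.3 equiv), MeOH/THF, 0 °C; AcOH quench
Reagents that add atoms: none
Why: Base-catalysed transesterification (methanolysis) of the aryl acetate is much faster than opening of the lactone, which would in any case reclose on neutralisation, and any acetyl group that has migrated to an aliphatic hydroxyl is cleaved under the same conditions.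

**Step 16**
Reactants: 25 the dibenzyl ether
Product: 26 the target, (3R,4R)-4-{4-hydroxy-3-[(1R,2R)-1,3-dihydroxy-1-(4-hydroxy-3-methoxyphenyl)propan-2-yl]-5-methoxybenzyl}-3-(4-hydroxy-3-methoxybenzyl)dihydrofuran-2(3H)-one
Conditions: H2 (1 atm), 10 % Pd/C, EtOAc/EtOH, rt
Reagents that add atoms: none
Why: Catalytic hydrogenolysis of the two aryl benzyl ethers, with neutral solvent, low pressure and stopping at full conversion to keep the secondary benzylic C7–OH bond intact.

**Compound list**
1 | 3-(4-hydroxy-3-methoxyphenyl)propanoic acid (dihydroferulic acid) | COc1cc(CCC(=O)O)ccc1O | starting material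
2 | tert-butyldimethylsilyl 3-[4-(tert-butyldimethylsilyloxy)-3-methoxyphenyl]propanoate | COc1cc(CCC(=O)O[Si](C)(C)C(C)(C)C)ccc1O[Si](C)(C)C(C)(C)C | intermediate
3 | 3-[4-(tert-butyldimethylsilyloxy)-3-methoxyphenyl]propanoic acid | COc1cc(CCC(=O)O)ccc1O[Si](C)(C)C(C)(C)C | intermediate
4 | (S)-4-benzyl-1,3-oxazolidin-2-one | O=C1N[C@@H](Cc2ccccc2)CO1 | starting material
5 | mixed pivalic anhydride of 3 | COc1cc(CCC(=O)OC(=O)C(C)(C)C)ccc1O[Si](C)(C)C(C)(C)C | intermediate
6 | (S)-4-benzyl-3-{3-[4-(tert-butyldimethylsilyloxy)-3-methoxyphenyl]propanoyl}-1,3-oxazolidin-2-one | COc1cc(CCC(=O)N2C(=O)OC[C@@H]2Cc2ccccc2)ccc1O[Si](C)(C)C(C)(C)C | intermediate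
7 | sodium (Z)-enolate of 6 | [Na+].[O-]/C(=C\Cc1ccc(O[Si](C)(C)C(C)(C)C)c(OC)c1)N1C(=O)OC[C@@H]1Cc1ccccc1 | intermediate
8 | tert-butyl (3R)-4-[(4S)-4-benzyl-2-oxo-1,3-oxazolidin-3-yl]-3-[4-(tert-butyldimethylsilyloxy)-3-methoxybenzyl]-4-oxobutanoate | COc1cc(C[C@H](CC(=O)OC(C)(C)C)C(=O)N2C(=O)OC[C@@H]2Cc2ccccc2)ccc1O[Si](C)(C)C(C)(C)C | intermediate
9 | tert-butyl (R)-4-hydroxy-3-[4-(tert-butyldimethylsilyloxy)-3-methoxybenzyl]butanoate | COc1cc(C[C@H](CC(=O)OC(C)(C)C)CO)ccc1O[Si](C)(C)C(C)(C)C | intermediate
10 | (R)-4-[4-(tert-butyldimethylsilyloxy)-3-methoxybenzyl]dihydrofuran-2(3H)-one | COc1cc(C[C@@H]2CC(=O)OC2)ccc1O[Si](C)(C)C(C)(C)C | intermediate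
11 | 4-benzyloxy-3-methoxybenzyl alcohol | COc1cc(CO)ccc1OCc1ccccc1 | starting material
12 | 4-benzyloxy-3-methoxybenzyl bromide | COc1cc(CBr)ccc1OCc1ccccc1 | intermediate
13 | lithium enolate of 10 | [Li+].[O-]C1=C[C@@H](Cc2ccc(O[Si](C)(C)C(C)(C)C)c(OC)c2)CO1 | intermediate
14 | (3R,4R)-3-(4-benzyloxy-3-methoxybenzyl)-4-[4-(tert-butyldimethylsilyloxy)-3-methoxybenzyl]dihydrofuran-2(3H)-one | COc1cc(C[C@H]2C(=O)OC[C@@H]2Cc2ccc(O[Si](C)(C)C(C)(C)C)c(OC)c2)ccc1OCc1ccccc1 | intermediate
15 | (3R,4R)-3-(4-benzyloxy-3-methoxybenzyl)-4-(4-hydroxy-3-methoxybenzyl)dihydrofuran-2(3H)-one | COc1cc(C[C@H]2C(=O)OC[C@@H]2Cc2ccc(O)c(OC)c2)ccc1OCc1ccccc1 | intermediate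
16 | (3R,4R)-3-(4-benzyloxy-3-methoxybenzyl)-4-(4-hydroxy-3-iodo-5-methoxybenzyl)dihydrofuran-2(3H)-one | COc1cc(C[C@H]2C(=O)OC[C@@H]2Cc2cc(OC)c(O)c(I)c2)ccc1OCc1ccccc1 | intermediate
17 | (3R,4R)-4-(4-acetoxy-3-iodo-5-methoxybenzyl)-3-(4-benzyloxy-3-methoxybenzyl)dihydrofuran-2(3H)-one | COc1cc(C[C@H]2C(=O)OC[C@@H]2Cc2cc(OC)c(OC(C)=O)c(I)c2)ccc1OCc1ccccc1 | intermediate
18 | 2-methoxy-4-vinylphenol | C=Cc1ccc(O)c(OC)c1 | starting material
19 | 1-benzyloxy-2-methoxy-4-vinylbenzene | C=Cc1ccc(OCc2ccccc2)c(OC)c1 | intermediate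
20 | (3R,4R)-4-{4-acetoxy-3-[(E)-2-(4-benzyloxy-3-methoxyphenyl)ethenyl]-5-methoxybenzyl}-3-(4-benzyloxy-3-methoxybenzyl)dihydrofuran-2(3H)-one | COc1cc(C[C@H]2C(=O)OC[C@@H]2Cc2cc(OC)c(OC(C)=O)c(/C=C/c3ccc(OCc4ccccc4)c(OC)c3)c2)ccc1OCc1ccccc1 | intermediate
21 | formaldehyde (used as paraformaldehyde) | C=O | starting material
22 | (3R,4R)-4-{4-acetoxy-3-[(4R,5R)-4-(4-benzyloxy-3-methoxyphenyl)-1,3-dioxan-5-yl]-5-methoxybenzyl}-3-(4-benzyloxy-3-methoxybenzyl)dihydrofuran-2(3H)-one | COc1cc(C[C@H]2C(=O)OC[C@@H]2Cc2cc(OC)c(OC(C)=O)c([C@@H]3COCO[C@H]3c3ccc(OCc4ccccc4)c(OC)c3)c2)ccc1OCc1ccccc1 | intermediate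
23 | C9 trimethylsilyl ether and C7 O-(2,2'-bipyridinium-1-ylmethyl) ether triflate of diol 24 (drawn as one of two regioisomers that hydrolyse to the same diol) | COc1cc(C[C@H]2C(=O)OC[C@@H]2Cc2cc(OC)c(OC(C)=O)c([C@H](CO[Si](C)(C)C)[C@@H](OC[n+]3ccccc3-c3ccccn3)c3ccc(OCc4ccccc4)c(OC)c3)c2)ccc1OCc1ccccc1.[O-]S(=O)(=O)C(F)(F)F | intermediate
24 | (3R,4R)-4-{4-acetoxy-3-[(1R,2R)-1-(4-benzyloxy-3-methoxyphenyl)-1,3-dihydroxypropan-2-yl]-5-methoxybenzyl}-3-(4-benzyloxy-3-methoxybenzyl)dihydrofuran-2(3H)-one | COc1cc(C[C@H]2C(=O)OC[C@@H]2Cc2cc(OC)c(OC(C)=O)c([C@H](CO)[C@@H](O)c3ccc(OCc4ccccc4)c(OC)c3)c2)ccc1OCc1ccccc1 | intermediate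
25 | (3R,4R)-3-(4-benzyloxy-3-methoxybenzyl)-4-{3-[(1R,2R)-1-(4-benzyloxy-3-methoxyphenyl)-1,3-dihydroxypropan-2-yl]-4-hydroxy-5-methoxybenzyl}dihydrofuran-2(3H)-one | COc1cc(C[C@H]2C(=O)OC[C@@H]2Cc2cc(OC)c(O)c([C@H](CO)[C@@H](O)c3ccc(OCc4ccccc4)c(OC)c3)c2)ccc1OCc1ccccc1 | intermediate
26 | (3R,4R)-4-{4-hydroxy-3-[(1R,2R)-1,3-dihydroxy-1-(4-hydroxy-3-methoxyphenyl)propan-2-yl]-5-methoxybenzyl}-3-(4-hydroxy-3-methoxybenzyl)dihydrofuran-2(3H)-one (CNP0109231.2) | COc1cc(C[C@H]2C(=O)OC[C@@H]2Cc2cc(OC)c(O)c([C@H](CO)[C@@H](O)c3ccc(O)c(OC)c3)c2)ccc1O | target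

**Step count**
Total: 16 steps. Longest linear sequence: 14 steps (steps 1–5, 7–10, 12–16); steps 6 and 11 are side branches.

**Steps most likely to fail**

Step 13 (key step). The confined acid may not accommodate the large and slowly reacting stilbene. Formaldehyde may alkylate the electron-rich rings A and C faster than the alkene reacts. A long-lived C7 cation may erode face selection at C8. The fallback uses known chemistry, sets out from iodide 17 and comes back at diol acetate 24. Negishi coupling of 17 with the Reformatsky reagent BrZnCH2CO2tBu (Pd2(dba)3, XPhos, THF) should give the ring B tert-butyl arylacetate F1, and TFA in CH2Cl2 the arylacetic acid F2. Coupling with (R)-4-benzyl-1,3-oxazolidin-2-one (DCC, DMAP, CH2Cl2) gives the arylacetyl imide F3. A magnesium-catalysed Evans anti-aldol reaction (MgCl2 cat., Et3N, TMSCl, EtOAc) with 4-benzyloxy-3-methoxybenzaldehyde should give the silylated anti-aldol adduct F4; the soft enolisation touches only the chelating imide and not the lactone, and the (R)-auxiliary is expected to give the (2S,3R) adduct, which corresponds to 7R,8R. TFA/MeOH then frees the hydroxy imide F5, and NaBH4 in THF/H2O at 0 °C removes the auxiliary reductively to give 24.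

Step 14. The silyl triflate may ionise the para-benzyloxybenzylic C7–O bond with loss of configuration at C7, or the acetal may open incompletely. The fallback sets out from dioxane 22 and comes back at target 26. Hydrogenolysis at the dioxane stage (H2, Pd/C, EtOAc; aryl benzyl ethers cleave much faster than the cyclic benzylic ether) should give the bisphenol dioxane F6. Ac2O/pyridine converts it into the triacetate dioxane F7, in which ring C no longer stabilises a C7 cation. Classical acetolysis (Ac2O, cat. H2SO4, 0 °C) opens the methylene acetal to the acetate/acetoxymethyl ether F8 (its regioisomer converges). K2CO3 in MeOH then removes all acetyl groups and the acetoxymethyl group to give 26.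

Step 12. Insertion at the internal alkene carbon would give the 1,1-diarylethene isomer, and base at 90 °C may cleave the aryl acetate or polymerise the styrene. The fallback sets out from styrene 19 and comes back at stilbene 20. Cross-metathesis of 19 with vinylboronic acid pinacol ester (second-generation Grubbs catalyst, CH2Cl2, 40 °C) should give the (E)-styrylboronic ester F9. Suzuki–Miyaura coupling of F9 with iodide 17 (PdCl2(dppf), CsF, dioxane, 80 °C) then gives 20, with the attachment site and the E geometry fixed by the boronate.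

**Further compounds**
F1 | step 13 | tert-butyl ester of the ring B arylacetic acid (CH2CO2tBu in place of iodine in 17) | COc1cc(C[C@H]2C(=O)OC[C@@H]2Cc2cc(OC)c(OC(C)=O)c(CC(=O)OC(C)(C)C)c2)ccc1OCc1ccccc1
F2 | step 13 | ring B arylacetic acid (CH2CO2H in place of iodine in 17) | COc1cc(C[C@H]2C(=O)OC[C@@H]2Cc2cc(OC)c(OC(C)=O)c(CC(=O)O)c2)ccc1OCc1ccccc1
F3 | step 13 | (R)-4-benzyl-3-(arylacetyl)-1,3-oxazolidin-2-one of F2 | COc1cc(C[C@H]2C(=O)OC[C@@H]2Cc2cc(OC)c(OC(C)=O)c(CC(=O)N3C(=O)OC[C@H]3Cc3ccccc3)c2)ccc1OCc1ccccc1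
F4 | step 13 | (2S,3R)-anti-aldol adduct of F3 with 4-benzyloxy-3-methoxybenzaldehyde as its trimethylsilyl ether | COc1cc(C[C@H]2C(=O)OC[C@@H]2Cc2cc(OC)c(OC(C)=O)c([C@H](C(=O)N3C(=O)OC[C@H]3Cc3ccccc3)[C@@H](O[Si](C)(C)C)c3ccc(OCc4ccccc4)c(OC)c3)c2)ccc1OCc1ccccc1
F5 | step 13 | (2S,3R)-anti-aldol adduct with free hydroxyl | COc1cc(C[C@H]2C(=O)OC[C@@H]2Cc2cc(OC)c(OC(C)=O)c([C@H](C(=O)N3C(=O)OC[C@H]3Cc3ccccc3)[C@@H](O)c3ccc(OCc4ccccc4)c(OC)c3)c2)ccc1OCc1ccccc1
F6 | step 14 | bisphenol dioxane (22 without its two benzyl groups) | COc1cc(C[C@H]2C(=O)OC[C@@H]2Cc2cc(OC)c(OC(C)=O)c([C@@H]3COCO[C@H]3c3ccc(O)c(OC)c3)c2)ccc1O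
F7 | step 14 | triacetate dioxane | COc1cc(C[C@H]2C(=O)OC[C@@H]2Cc2cc(OC)c(OC(C)=O)c([C@@H]3COCO[C@H]3c3ccc(OC(C)=O)c(OC)c3)c2)ccc1OC(C)=O
F8 | step 14 | acetolysis product with C9 acetate and C7 acetoxymethyl ether and three aryl acetates | COc1cc(C[C@H]2C(=O)OC[C@@H]2Cc2cc(OC)c(OC(C)=O)c([C@H](COC(C)=O)[C@@H](OCOC(C)=O)c3ccc(OC(C)=O)c(OC)c3)c2)ccc1OC(C)=O
F9 | step 12 | (E)-2-[2-(4-benzyloxy-3-methoxyphenyl)ethenyl]-4,4,5,5-tetramethyl-1,3,2-dioxaborolane | COc1cc(/C=C/B2OC(C)(C)C(C)(C)O2)ccc1OCc1ccccc1
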